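**Strategy.** Everything rests on building the benzene ring of the phthalide (C3a–C4–C5–C6–C7–C7a) instead of buying it. The meta C5/C7 methoxy groups, with the C1 carbonyl on C7a beside C7–OMe and the C3 carbinol on C3a, map onto 1,3-dimethoxycyclohexa-1,3-diene plus a 4-oxygenated 2-ynoate. One Alder–Rickert operation (Diels–Alder, then ethylene loss) forms C3a–C4 and C7–C7a and delivers the arene with ester and side chain already ortho. The precursor is an (S)-4-silyloxy-2-ynoate carrying the complete dioxo chain, its stereocentre set by catalytic asymmetric propiolate addition; fluoride then releases O2 for lactonisation.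

Key step: step 6

Assumption: (R,R)-ProPhenol is taken to deliver the alkynylzinc to the Re face of the aldehyde, the face that leads to the (S)-carbinol; an MTPA-ester check on 9 is planned, and the (S,S)-ligand would replace it without other change if the sense proved opposite.

**Step 1**
Reactants: 1 11-bromoundecan-1-ol
Product: 3 11-hydroxyundecanal, via alkoxyammonium bromide 2 (not isolated)
Conditions: Me3N–O (anhydrous, 4 equiv), DMSO, rt → 40 °C
Reagents that add atoms: trimethylamine N-oxide, C[N+](C)(C)[O-]
Why: Kornblum oxidation in its amine N-oxide variant: SN2 attack of the N-oxide oxygen on the primary bromide should give alkoxyammonium salt 2, from which a second N-oxide removes an α-proton to release the aldehyde and trimethylamine, the free hydroxyl being inert and the later 1,4-diketone and ynoate never being exposed to this step.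

**Step 2**
Reactants: 3 11-hydroxyundecanal; 4 but-3-en-2-one
Product: 5 15-hydroxypentadecane-2,5-dione
Conditions: 3-benzyl-5-(2-hydroxyethyl)-4-methylthiazolium chloride (10 mol %), Et3N (30 mol %), 4 (1.3 equiv), EtOH, 75 °C
Reagents that add atoms: none
Why: Stetter reaction: the thiazol-2-ylidene turns the aldehyde into a nucleophilic Breslow intermediate that should add 1,4 to butenone and release the 1,4-diketone, a standard pairing (unbranched aliphatic aldehyde, methyl vinyl ketone) in which the primary hydroxyl is as innocent as the ethanol solvent.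

**Step 3**
Reactants: 5 15-hydroxypentadecane-2,5-dione
Product: 6 11,14-dioxopentadecanal
Conditions: TEMPO (10 mol %), PhI(OAc)2 (1.1 equiv), CH2Cl2, rt
Reagents that add atoms: none
Why: TEMPO (oxoammonium) oxidation with a hypervalent iodine co-oxidant should stop cleanly at the aldehyde and cannot touch the two ketones, and the near-neutral medium does not enolise the 1,4-diketone.

**Step 4**
Reactants: 6 11,14-dioxopentadecanal; 7 methyl propiolate
Product: 9 methyl (4S)-4-hydroxy-14,17-dioxooctadec-2-ynoate, via methylzinc alkynide 8 (not isolated)
Conditions: 7 (3 equiv), Me2Zn (3 equiv), (R,R)-ProPhenol (20 mol %), Ph3P=O (40 mol %), toluene, 0–4 °C, slow addition of 6; then aq. NH4Cl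
Reagents that add atoms: none
Why: Zn–ProPhenol-catalysed asymmetric alkynylation: dimethylzinc metalates the propiolate to alkynylzinc 8, and the dinuclear zinc–ligand pocket should hold the aldehyde so that the alkynyl group is delivered to its Re face, setting C4 as S (O > alkynyl > alkyl > H), while the much less electrophilic ketones should not compete at this temperature and slow aldehyde addition limits aldol pathways.

**Step 5**
Reactants: 9 methyl (4S)-4-hydroxy-14,17-dioxooctadec-2-ynoate
Product: 10 methyl (4S)-4-(tert-butyldimethylsilyloxy)-14,17-dioxooctadec-2-ynoate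
Conditions: TBSCl (1.3 equiv), imidazole (2.5 equiv), DMF, 0 °C → rt
Reagents that add atoms: tert-butyldimethylsilyl chloride, CC(C)(C)[Si](C)(C)Cl
Why: Standard silyl ether formation through the N-silylimidazolium species; no bond at C4 is touched, and the TBS group is chosen because it should survive a neutral melt at 180 °C yet fall to fluoride.

**Step 6**
Reactants: 10 methyl (4S)-4-(tert-butyldimethylsilyloxy)-14,17-dioxooctadec-2-ynoate; 11 1,5-dimethoxycyclohexa-1,4-diene
Product: 14 methyl 2-[(1S)-1-(tert-butyldimethylsilyloxy)-11,14-dioxopentadecyl]-4,6-dimethoxybenzoate, via conjugated diene 12 (not isolated), via bicyclooctadiene adduct 13 (not isolated)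
Conditions: 11 (4 equiv), dichloromaleic anhydride (1 mol %), neat, sealed tube, 180 °C
Reagents that add atoms: none
Why: In the hot melt the skipped diene 11 is conjugated (dichloromaleic anhydride as isomerisation catalyst) to 1,3-dimethoxycyclohexa-1,3-diene 12, whose HOMO should engage the LUMO of ynoate 10 in a concerted, asynchronous normal-demand [4+2] cycloaddition to give bicyclo[2.2.2]octa-2,5-diene 13; a retro-[4+2] then expels the saturated two-carbon bridge as ethylene, irreversibly, since a gas leaves and a benzene ring is gained. The closest known reaction type is the Alder–Rickert synthesis of 6-substituted 2,4-dimethoxybenzoates from 1,3-dialkoxycyclohexadienes and acetylenic esters. The one ring closed is the benzene ring C3a–C4–C5–C6–C7–C7a, closed by intermolecular cycloaddition (bonds C3a–C4 and C7–C7a) and made aromatic by cycloreversion. No stereocentre is created in 14: the two bridgehead centres of 13 vanish on aromatisation, and the carbinol centre is carried through as S because no bond to it is made or broken and its silyl ether offers no ionisation or elimination pathway under neutral thermolysis. The step needs regioselectivity, secured by matched polarisation: the unsubstituted diene terminus, which is the β-carbon of both enol ethers and so carries the largest HOMO coefficient, bonds to the electrophilic ynoate β-carbon, so the methoxy-bearing terminus joins the ester-bearing carbon and the ester ends up between C7–OMe and the side chain. It also needs chemoselectivity, which should hold because the two chain ketones are neither dienes nor dienophiles under these conditions.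

**Step 7**
Reactants: 14 methyl 2-[(1S)-1-(tert-butyldimethylsilyloxy)-11,14-dioxopentadecyl]-4,6-dimethoxybenzoate
Product: 16 CJ-13,015 [(3S)-5,7-dimethoxy-3-(10,13-dioxotetradecyl)-2-benzofuran-1(3H)-one], via hydroxy ester 15 (not isolated)
Conditions: TBAF (1.5 equiv), AcOH (1.5 equiv), THF, 0 °C → rt
Reagents that add atoms: none
Why: Fluoride-induced desilylation gives hydroxy ester 15, whose benzylic hydroxyl sits ortho to the ester and should close the five-membered lactone by intramolecular transesterification with loss of methanol, the C3–O bond never being broken (S retained) and the acetic acid buffer keeping the 1,4-diketone from base-mediated aldol cyclisation.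

**Compound list**

1 | 11-bromoundecan-1-ol | OCCCCCCCCCCCBr | starting material
2 | (11-hydroxyundecyloxy)trimethylammonium bromide | C[N+](C)(C)OCCCCCCCCCCCO.[Br-] | intermediate (not isolated)
3 | 11-hydroxyundecanal | OCCCCCCCCCCC=O | intermediate
4 | but-3-en-2-one | CC(=O)C=C | starting material
5 | 15-hydroxypentadecane-2,5-dione | CC(=O)CCC(=O)CCCCCCCCCCO | intermediate
6 | 11,14-dioxopentadecanal | CC(=O)CCC(=O)CCCCCCCCCC=O | intermediate
7 | methyl propiolate (methyl prop-2-ynoate) | COC(=O)C#C | starting material
8 | methyl 3-(methylzincio)prop-2-ynoate | COC(=O)C#C[Zn]C | intermediate (not isolated)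
9 | methyl (4S)-4-hydroxy-14,17-dioxooctadec-2-ynoate | COC(=O)C#C[C@H](CCCCCCCCCC(=O)CCC(C)=O)O | intermediate
10 | methyl (4S)-4-(tert-butyldimethylsilyloxy)-14,17-dioxooctadec-2-ynoate | COC(=O)C#C[C@H](CCCCCCCCCC(=O)CCC(C)=O)O[Si](C)(C)C(C)(C)C | intermediate
11 | 1,5-dimethoxycyclohexa-1,4-diene | COC1=CCC=C(OC)C1 | starting material
12 | 1,3-dimethoxycyclohexa-1,3-diene | COC1=CC(OC)=CCC1 | intermediate (not isolated)
13 | methyl 3-[(1S)-1-(tert-butyldimethylsilyloxy)-11,14-dioxopentadecyl]-1,5-dimethoxybicyclo[2.2.2]octa-2,5-diene-2-carboxylate (both bridgehead configurations, side chain S) | COC(=O)C1=C([C@H](CCCCCCCCCC(=O)CCC(C)=O)O[Si](C)(C)C(C)(C)C)C2CCC1(OC)C=C2OC | intermediate (not isolated)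
14 | methyl 2-[(1S)-1-(tert-butyldimethylsilyloxy)-11,14-dioxopentadecyl]-4,6-dimethoxybenzoate | COC(=O)c1c(OC)cc(OC)cc1[C@H](CCCCCCCCCC(=O)CCC(C)=O)O[Si](C)(C)C(C)(C)C | intermediate
15 | methyl 2-[(1S)-1-hydroxy-11,14-dioxopentadecyl]-4,6-dimethoxybenzoate | COC(=O)c1c(OC)cc(OC)cc1[C@H](CCCCCCCCCC(=O)CCC(C)=O)O | intermediate (not isolated)
16 | CJ-13,015, (3S)-5,7-dimethoxy-3-(10,13-dioxotetradecyl)-2-benzofuran-1(3H)-one | COc1cc(OC)c2c(c1)[C@H](CCCCCCCCCC(=O)CCC(C)=O)OC2=O | target

**Step count and risks**

Total steps: 7. Longest linear sequence: 7 steps (1 → 3 → 5 → 6 → 9 → 10 → 14 → 16); 4, 7 and 11 enter as purchased.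

Steps most likely to fail:

1. Step 6 (key step). The cycloaddition at the β-branched ynoate may be slow enough that thermal loss of the silyl group or disproportionation of the diene wins before the adduct forms. Fallback, setting out from 10 and returning at 14: 10 is heated with the acyclic ketene-acetal diene 1,1-dimethoxy-3-(trimethylsilyloxy)buta-1,3-diene (toluene, 110 °C). Its CH2 terminus should bond to the ynoate β-carbon for the same polarity reason, giving methyl 2-[(1S)-1-(tert-butyldimethylsilyloxy)-11,14-dioxopentadecyl]-6,6-dimethoxy-4-(trimethylsilyloxy)cyclohexa-1,4-diene-1-carboxylate F1. This aromatises by elimination of methanol instead of by cycloreversion and, after mild acidic work-up that removes the aryl trimethylsilyl group, gives methyl 2-[(1S)-1-(tert-butyldimethylsilyloxy)-11,14-dioxopentadecyl]-4-hydroxy-6-methoxybenzoate F2. O-Methylation of the unhindered phenol (MeI, K2CO3, acetone) then gives 14.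

2. Step 4. Facial selectivity may be poor with an unbranched, enolisable aldehyde, or aldol condensation may compete under the zinc alkoxide conditions. Fallback, setting out from 6 and returning at 9: lithiated 7 (LiHMDS, THF, −78 °C) is added to the aldehyde, which should react ahead of the ketones at this temperature, to give racemic methyl 4-hydroxy-14,17-dioxooctadec-2-ynoate F3. Oxidation (Dess–Martin periodinane, NaHCO3, CH2Cl2) gives methyl 4,14,17-trioxooctadec-2-ynoate F4. Reduction with (S)-Alpine-Borane (THF, rt) should reduce only the alkynyl ketone, with the alkyne acting as the small group, and so give the (S)-alcohol 9.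

3. Step 1. Displacement of the unactivated bromide by the N-oxide may be sluggish, and the hydroxy aldehyde already formed may self-condense during the long reaction. Fallback, setting out from 1 and returning at 5: the bromide is displaced by acetate (KOAc, DMF, 80 °C) to give 11-hydroxyundecyl acetate F5. The free alcohol is oxidised (TEMPO, PhI(OAc)2, CH2Cl2) to 11-oxoundecyl acetate F6. The Stetter reaction with 4 under the conditions of step 2 gives 11,14-dioxopentadecyl acetate F7, and methanolysis (K2CO3, MeOH, rt) gives 5.

**Further compounds**

F1 | step 6 | methyl 2-[(1S)-1-(tert-butyldimethylsilyloxy)-11,14-dioxopentadecyl]-6,6-dimethoxy-4-(trimethylsilyloxy)cyclohexa-1,4-diene-1-carboxylate | COC(=O)C1=C([C@H](CCCCCCCCCC(=O)CCC(C)=O)O[Si](C)(C)C(C)(C)C)CC(O[Si](C)(C)C)=CC1(OC)OC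
F2 | step 6 | methyl 2-[(1S)-1-(tert-butyldimethylsilyloxy)-11,14-dioxopentadecyl]-4-hydroxy-6-methoxybenzoate | COC(=O)c1c(OC)cc(O)cc1[C@H](CCCCCCCCCC(=O)CCC(C)=O)O[Si](C)(C)C(C)(C)C
F3 | step 4 | methyl (4RS)-4-hydroxy-14,17-dioxooctadec-2-ynoate (racemic) | COC(=O)C#CC(O)CCCCCCCCCC(=O)CCC(C)=O
F4 | step 4 | methyl 4,14,17-trioxooctadec-2-ynoate | COC(=O)C#CC(=O)CCCCCCCCCC(=O)CCC(C)=O
F5 | step 1 | 11-hydroxyundecyl acetate | CC(=O)OCCCCCCCCCCCO
F6 | step 1 | 11-oxoundecyl acetate | CC(=O)OCCCCCCCCCCC=O
F7 | step 1 | 11,14-dioxopentadecyl acetate | CC(=O)OCCCCCCCCCCC(=O)CCC(C)=O
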